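The numbers in the tables are calculated from invented constants; scatter was added.

A small charge ends with a larger share of Z at the same time than a large one, and that looks wrong. In the east run, 0.67 M of solid X with 0.98 equiv of J has a Z fraction of 40.8 % at 2.00 min. In the north run, 1.5 M with the same equivalents gives 25.6 % at that time, taken midway between its readings at 1.50 min and 2.50 min, so the north fraction is lower. Yet a second-order step between two dissolved partners, taken by itself at fixed equivalents, gains fraction faster in a richer flask.

| setting | east | north | flask |
|---|---|---|---|
| X | 0.67 M | 1.5 M | 1.0 M |
| J | 0.98 equiv | 0.98 equiv | 0.980 equiv |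
| remark | run made earlier | run made earlier |  |
| time |  |  | 2.0 min |

| run | time / min | Z / % | X / % |
|---|---|---|---|
| east | 0.333 | 3.7 | 89.5 |
| east | 0.667 | 10.4 | 80.3 |
| east | 1.00 | 20.9 | 72.3 |
| east | 1.33 | 27.5 | 64.7 |
| east | 1.50 | 30.0 | 60.9 |
| east | 2.00 | 40.8 | 50.3 |
| east | 2.50 | 49.0 | 40.1 |
| north | 0.200 | 1.6 | 97.9 |
| north | 0.333 | 2.5 | 95.7 |
| north | 0.417 | 6.0 | 93.7 |
| north | 0.667 | 8.1 | 91.9 |
| north | 1.00 | 10.9 | 86.3 |
| north | 1.50 | 18.4 | 77.9 |
| north | 2.50 | 32.8 | 67.2 |

(readings scatter by 1 percentage point)

- given per volume of solution although it is solid: X
- at the start none of X is in solution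

* how much Z there is at 2.0 min, in percent of the X charged
* the change that raises the amount of Z at 2.0 min, in percent of the X charged most ("none" if none brings more than 2 percentage points) (Saturday's / Friday's / Thursday's / none)
* amount of Z at 2.0 min, in percent of the X charged, after Saturday's

- Saturday's: doubling the dissolution coefficient of X, all else as stated
- Friday's: doubling the amount of J, all else as stated
- Thursday's: doubling the solubility of X, all else as stated

Logarithms clear this up. From east to north the charge rises by 0.350 of a power of ten, while the Z fraction falls by 0.202. Their ratio, 0.578, I call the charge exponent: powers of ten lost in Z fraction per power of ten gained in charge, at fixed time and equivalents. Z made at one molar rate whatever the charge gives an exponent of one, and a second-order step between dissolved partners gives a negative exponent. This reading lies between them: from east to north the charge rises by a factor of 2.24 and the molar amount of Z by a factor of 1.40, so the fraction sinks without any contradiction.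

The flask has 1.0 M, which is 0.174 above east on the logarithmic scale, so I take 0.101 off the logarithm of the east fraction. At 2.0 min I commit to a Z fraction of 32.4 %.

The forecast, reckoned from rates, gives 32 % (28 % to 36 %), names Thursday's as the best change, and gives 44 % (38 % to 51 %) after Saturday's. Its ground is that “dissolution mostly limits the rate, though not entirely”.

The flask gives 33.2 %.

    X ⇌ L, rate k1*(cs1 - [L]) while solid is left; crystals form when [L] > cs1 (solubility = 0.170 M, k = 0.0240 s⁻¹)
    L + J → Z + D (k = 0.0900 M⁻¹ s⁻¹)

That is 0.80 percentage points above my fraction, and Thursday's does win, with a gain of 27 points, while Saturday's reaches 50.6 %, 6.6 points above the forecast. In the flask at 1.00 min, L, the dissolved form of X, stands at 23.8 % of saturation. The exponent also serves a second flask: the east run at 2.50 min, without its scatter, holds 51.1 % of Z, and raising its charge to 1.0 M at the same equivalents and time should bring that to 40.5 %. That flask stands at 41.4 %.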